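The butenolide ring (O1–C2–C3–C4–C5) is cut at C3–C4 and O1–C2. The cut exploits the fact that C5, C4 and the C4 carboxyl make up a 3-oxygenated fatty acid, whereas C2, C3 and the C3 methyl make up pyruvate. In a single operation the dianion of a (3S)-3-hydroxy ester adds through its α-carbon to the ketone of methyl pyruvate, and the C5 oxygen then closes the γ-lactone on the pyruvate ester. The precursor is tert-butyl (3S)-3-hydroxy-16-(2-methyl-1,3-dioxolan-2-yl)hexadecanoate: C5 is already set, the distal ketone is masked as a dioxolane, and the tert-butyl ester allows an acid-only end game.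

Key step: step 6

Remark on numbering and stereochemistry: ring atoms are O1, C2 (lactone C=O), C3 (methyl-bearing), C4 (carboxyl-bearing) and C5 (chain-bearing, S in the target). The centres formed at C3 and C4 in step 6 are expected as mixtures, are drawn without configuration, and are removed in step 7.

Step 1
Reactants: 1 ω-pentadecalactone; 2 methyllithium
Product: 4 16-hydroxyhexadecan-2-one, via lithium hemiketal alkoxide 3 (not isolated)
Conditions: MeLi (1.05 equiv), THF, −78 °C; AcOH, −78 °C
Reagents that add atoms: methyllithium, [Li]C
Why: Nucleophilic acyl substitution of a lactone by one equivalent of an organolithium; at −78 °C the tetrahedral adduct 3 should persist until the cold acidic quench, so the ketone is released only after the methyllithium is destroyed and double addition is held back.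

Step 2
Reactants: 4 16-hydroxyhexadecan-2-one
Product: 6 15-oxohexadecanoic acid, via 15-oxohexadecanal 5 (not isolated)
Conditions: TEMPO (cat.), PhI(OAc)2 (2.2 equiv), MeCN–CH2Cl2–H2O, rt
Reagents that add atoms: water, O
Why: Oxoammonium (TEMPO/PhI(OAc)2) oxidation takes the primary alcohol through aldehyde 5 and its hydrate to the acid, while the ketone is inert to the oxidant and no acid-labile group is yet present.

Step 3
Reactants: 6 15-oxohexadecanoic acid; 7 Meldrum's acid; 8 tert-butanol
Product: 10 tert-butyl 3,17-dioxooctadecanoate, via acyl Meldrum's acid 9 (not isolated)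
Conditions: Meldrum's acid, DCC, DMAP, CH2Cl2, 0 °C → rt; then t-BuOH, toluene, 90 °C
Reagents that add atoms: Meldrum's acid, CC1(C)OC(=O)CC(=O)O1; tert-butanol, CC(C)(C)O
Why: Oikawa–Yonemitsu β-keto ester synthesis, in which carbodiimide C-acylation of Meldrum's acid gives 9 and its thermolysis in the presence of tert-butanol expels acetone and CO2 to leave the tert-butyl 3-oxo ester, the ester group being chosen so that the C4 carboxyl can later be freed by acid alone.

Step 4
Reactants: 10 tert-butyl 3,17-dioxooctadecanoate
Product: 11 tert-butyl (3S)-3-hydroxy-17-oxooctadecanoate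
Conditions: H2 (10 atm), RuCl2[(S)-BINAP](dmf)n (0.5 mol %), MeOH, 50 °C
Reagents that add atoms: none
Why: Noyori asymmetric hydrogenation, in which the chelating β-keto ester is reduced under catalyst control and (S)-BINAP should deliver the (3S) carbinol (the future C5) by the established sense for 3-oxoalkanoates, whereas the remote methyl ketone lacks a chelating neighbour and is not reduced by BINAP–Ru dihalide catalysts.

Step 5
Reactants: 11 tert-butyl (3S)-3-hydroxy-17-oxooctadecanoate; 12 ethylene glycol
Product: 13 tert-butyl (3S)-3-hydroxy-16-(2-methyl-1,3-dioxolan-2-yl)hexadecanoate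
Conditions: HOCH2CH2OH, PPTS (cat.), benzene, reflux (Dean–Stark)
Reagents that add atoms: ethylene glycol, OCCO
Why: Acid-catalysed ketalisation with azeotropic removal of water, mild enough under PPTS to leave the tert-butyl ester and the β-hydroxy ester alone; placing it after the hydrogenation keeps the acid-labile dioxolane away from the HCl-bearing ruthenium catalyst in methanol.

Step 6
Reactants: 13 tert-butyl (3S)-3-hydroxy-16-(2-methyl-1,3-dioxolan-2-yl)hexadecanoate; 14 methyl pyruvate
Product: 18 tert-butyl (2S)-4-hydroxy-4-methyl-2-[13-(2-methyl-1,3-dioxolan-2-yl)tridecyl]-5-oxooxolane-3-carboxylate, via dilithium dianion 15 (not isolated), via dilithium aldolate 16 (not isolated), via open-chain dihydroxy diester 17 (not isolated)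
Conditions: LDA (2.2 equiv), THF, −78 → −20 °C; MeCOCO2Me (1.4 equiv), −78 °C; AcOH, −78 °C; then PPTS (cat.), toluene, 50 °C
Reagents that add atoms: methyl pyruvate, CC(=O)C(=O)OC
Why: Two equivalents of LDA convert 13 into the chelated alkoxide–enolate 15 (Fráter–Seebach dianion), in which the C5 oxygen is an alkoxide that cannot leave by β-elimination and C5 bears no acidic hydrogen, so the (S) centre is carried through unchanged. The enolate carbon (future C4) adds to the ketone carbonyl of methyl pyruvate, which is far more electrophilic than either ester, forming C3–C4 and giving aldolate 16; the closest known reaction type is the dianion aldol of β-hydroxy esters combined with the addition of lithium ester enolates to α-keto esters. After the cold acetic acid quench to 17, the C5 hydroxyl attacks the neighbouring pyruvate-derived methyl ester under PPTS and expels methanol, a 5-exo-trig acyl substitution that closes the γ-lactone (O1–C2), and this closure may already begin at the alkoxide stage. The tert-butyl ester cannot compete because it could only form a four-membered ring and is sterically shielded, so the two carboxyl carbons are distinguished automatically. New centres arise at C4 (expected anti to the C5 chain through attack on the chelate face away from it) and at C3 (uncontrolled), but both are erased in step 7 and need no control. The step needs only chemoselectivity, namely addition instead of proton transfer from the pyruvate methyl group and no retro-aldol, which the low temperature, the excess of pyruvate, the chelated dianion and the cold quench are meant to secure.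

Step 7
Reactants: 18 tert-butyl (2S)-4-hydroxy-4-methyl-2-[13-(2-methyl-1,3-dioxolan-2-yl)tridecyl]-5-oxooxolane-3-carboxylate
Product: 20 tert-butyl (2S)-4-methyl-2-[13-(2-methyl-1,3-dioxolan-2-yl)tridecyl]-5-oxo-2,5-dihydrofuran-3-carboxylate, via tertiary mesylate 19 (not isolated)
Conditions: MsCl (2 equiv), Et3N (4 equiv), CH2Cl2, 0 °C; cold aq. NH4Cl quench
Reagents that add atoms: none
Why: Sulfene-mediated mesylation of the tertiary C3 hydroxyl followed by E1cB elimination through the acidic C4–H (α to the ester) should give the tetrasubstituted C3=C4 alkene conjugated to both carbonyls from either diastereomer of 18, while triethylamine at 0 °C is too weak to remove the C5 γ-proton at a significant rate, so the (S) centre should be retained.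

Step 8
Reactants: 20 tert-butyl (2S)-4-methyl-2-[13-(2-methyl-1,3-dioxolan-2-yl)tridecyl]-5-oxo-2,5-dihydrofuran-3-carboxylate
Product: 22 (2S)-4-methyl-5-oxo-2-(14-oxopentadecyl)-2,5-dihydrofuran-3-carboxylic acid, via keto tert-butyl ester 21 (not isolated)
Conditions: TFA–H2O (9:1), CH2Cl2, 0 °C → rt
Reagents that add atoms: water, O
Why: Acidolysis, in which aqueous TFA first hydrolyses the dioxolane (giving 21) and then cleaves the tert-butyl ester by alkyl–oxygen fission with loss of isobutene, so ketone and acid are unmasked without any base that could epimerise C5 or move the double bond out of the ring.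

Compound list
1 | ω-pentadecalactone (oxacyclohexadecan-2-one) | O=C1CCCCCCCCCCCCCCO1 | starting material
2 | methyllithium | [Li]C | starting material
3 | lithium 2-methyl-1-oxacyclohexadecan-2-olate (tetrahedral adduct) | CC1([O-])CCCCCCCCCCCCCCO1.[Li+] | intermediate
4 | 16-hydroxyhexadecan-2-one | CC(=O)CCCCCCCCCCCCCCO | intermediate
5 | 15-oxohexadecanal | CC(=O)CCCCCCCCCCCCCC=O | intermediate
6 | 15-oxohexadecanoic acid | CC(=O)CCCCCCCCCCCCCC(=O)O | intermediate
7 | Meldrum's acid (2,2-dimethyl-1,3-dioxane-4,6-dione) | CC1(C)OC(=O)CC(=O)O1 | starting material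
8 | tert-butanol | CC(C)(C)O | starting material
9 | 5-(1-hydroxy-15-oxohexadecylidene)-2,2-dimethyl-1,3-dioxane-4,6-dione (acyl Meldrum's acid, enol form) | CC(=O)CCCCCCCCCCCCCC(O)=C1C(=O)OC(C)(C)OC1=O | intermediate
10 | tert-butyl 3,17-dioxooctadecanoate | CC(=O)CCCCCCCCCCCCCC(=O)CC(=O)OC(C)(C)C | intermediate
11 | tert-butyl (3S)-3-hydroxy-17-oxooctadecanoate | CC(=O)CCCCCCCCCCCCC[C@H](O)CC(=O)OC(C)(C)C | intermediate
12 | ethylene glycol | OCCO | starting material
13 | tert-butyl (3S)-3-hydroxy-16-(2-methyl-1,3-dioxolan-2-yl)hexadecanoate (key-step precursor) | CC1(CCCCCCCCCCCCC[C@H](O)CC(=O)OC(C)(C)C)OCCO1 | intermediate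
14 | methyl pyruvate | CC(=O)C(=O)OC | starting material
15 | dilithium alkoxide–enolate of 13 (enolate geometry not specified) | CC1(CCCCCCCCCCCCC[C@H]([O-])C=C([O-])OC(C)(C)C)OCCO1.[Li+].[Li+] | intermediate
16 | dilithium aldolate of 15 with methyl pyruvate (new centres unspecified) | CC1(CCCCCCCCCCCCC[C@H]([O-])C(C(=O)OC(C)(C)C)C(C)([O-])C(=O)OC)OCCO1.[Li+].[Li+] | intermediate
17 | 4-tert-butyl 1-methyl 2-hydroxy-3-[(1S)-1-hydroxy-14-(2-methyl-1,3-dioxolan-2-yl)tetradecyl]-2-methylbutanedioate (C2 and C3 unspecified) | CC1(CCCCCCCCCCCCC[C@H](O)C(C(=O)OC(C)(C)C)C(C)(O)C(=O)OC)OCCO1 | intermediate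
18 | tert-butyl (2S)-4-hydroxy-4-methyl-2-[13-(2-methyl-1,3-dioxolan-2-yl)tridecyl]-5-oxooxolane-3-carboxylate (ring C3 and C4 unspecified; key-step product) | CC1(CCCCCCCCCCCCC[C@@H]2OC(=O)C(C)(O)C2C(=O)OC(C)(C)C)OCCO1 | intermediate
19 | tert-butyl (2S)-4-methyl-4-(methylsulfonyloxy)-2-[13-(2-methyl-1,3-dioxolan-2-yl)tridecyl]-5-oxooxolane-3-carboxylate | CC1(CCCCCCCCCCCCC[C@@H]2OC(=O)C(C)(OS(C)(=O)=O)C2C(=O)OC(C)(C)C)OCCO1 | intermediate
20 | tert-butyl (2S)-4-methyl-2-[13-(2-methyl-1,3-dioxolan-2-yl)tridecyl]-5-oxo-2,5-dihydrofuran-3-carboxylate | CC1(CCCCCCCCCCCCC[C@@H]2OC(=O)C(C)=C2C(=O)OC(C)(C)C)OCCO1 | intermediate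
21 | tert-butyl (2S)-4-methyl-5-oxo-2-(14-oxopentadecyl)-2,5-dihydrofuran-3-carboxylate | CC(=O)CCCCCCCCCCCCC[C@@H]1OC(=O)C(C)=C1C(=O)OC(C)(C)C | intermediate
22 | (2S)-4-methyl-5-oxo-2-(14-oxopentadecyl)-2,5-dihydrofuran-3-carboxylic acid | CC(=O)CCCCCCCCCCCCC[C@@H]1OC(=O)C(C)=C1C(=O)O | target

Total step count: 8. Longest linear sequence: 8 steps (1 → 22).

Steps most likely to fail

Step 6. The strongly basic dianion may take a proton from the methyl group of methyl pyruvate instead of adding to its ketone (returning 13 and setting off pyruvate self-condensation), or the lithium aldolate may fragment by retro-aldol before the quench. The fallback moves the C3–C4 bond formation to neutral conditions. It sets out from 13: the dianion is generated as in step 6 and trapped on both oxygens with Me3SiCl to give the tert-butyl trimethylsilyl ketene acetal 3-O-trimethylsilyl ether F1. A Mukaiyama aldol addition of F1 to methyl pyruvate 14, catalysed by a copper(II) bis(oxazoline) triflate that binds only the chelating 1,2-dicarbonyl unit and leaves the dioxolane alone, should give the bis(trimethylsilyl) ether of the aldol adduct F2. TBAF buffered with AcOH then removes both silyl groups and gives 17, where the fallback rejoins the route ahead of the PPTS lactonisation to 18.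

Step 7. Sulfonylation of the hindered tertiary hydroxyl may stall, elimination may go towards the C3 methyl group (exocyclic alkene), or the amine may erode the configuration at C5 through γ-deprotonation of the product. The fallback avoids amine bases altogether and sets out from 18. Aqueous TFA first removes the tert-butyl ester and the dioxolane to give the hydroxy lactone keto acid F3. Heating in acetic anhydride should acetylate the C3 hydroxyl, activate the carboxyl and eliminate acetic acid across C3–C4, giving the acetic mixed anhydride of the butenolide acid F4. Stirring with water/THF hydrolyses the mixed anhydride and gives the target 22 directly.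

Step 1. The tetrahedral adduct of the macrocyclic lactone may collapse before the quench, so that a second methyllithium adds to the liberated ketone while lactone remains. The fallback sets out from 1: aminolysis with Me(MeO)NH·HCl and Me3Al gives the Weinreb amide 15-hydroxy-N-methoxy-N-methylpentadecanamide F5. Excess MeMgBr (the first equivalent is consumed by the hydroxyl) stops at the chelated adduct and returns 4 after work-up.

Further compounds
F1 | step 6 | tert-butyl trimethylsilyl ketene acetal of 13 with the 3-hydroxyl as trimethylsilyl ether | CC1(CCCCCCCCCCCCC[C@H](O[Si](C)(C)C)C=C(O[Si](C)(C)C)OC(C)(C)C)OCCO1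
F2 | step 6 | 4-tert-butyl 1-methyl 2-methyl-2-(trimethylsilyloxy)-3-[(1S)-14-(2-methyl-1,3-dioxolan-2-yl)-1-(trimethylsilyloxy)tetradecyl]butanedioate | CC1(CCCCCCCCCCCCC[C@H](O[Si](C)(C)C)C(C(=O)OC(C)(C)C)C(C)(O[Si](C)(C)C)C(=O)OC)OCCO1
F3 | step 7 | (2S)-4-hydroxy-4-methyl-5-oxo-2-(14-oxopentadecyl)oxolane-3-carboxylic acid | CC(=O)CCCCCCCCCCCCC[C@@H]1OC(=O)C(C)(O)C1C(=O)O
F4 | step 7 | acetic (2S)-4-methyl-5-oxo-2-(14-oxopentadecyl)-2,5-dihydrofuran-3-carboxylic anhydride | CC(=O)CCCCCCCCCCCCC[C@@H]1OC(=O)C(C)=C1C(=O)OC(C)=O
F5 | step 1 | 15-hydroxy-N-methoxy-N-methylpentadecanamide | CON(C)C(=O)CCCCCCCCCCCCCCO
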